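- Early times told me most. In the spring run the target already stood at 63.2% at the first reading, 0.833 min, and at 63.2% at the last, 10.0 min. Whatever makes target had therefore stopped within τ = 0.833 min, and τ is an upper bound on that working life.

| flask | substrate | first nucleophile | second nucleophile | remark | time |
|---|---|---|---|---|---|
| summer | 0.20 mM | 0.22 mM | 0.12 mM | run made earlier |  |
| spring | 0.20 mM | 0.22 mM | 0.080 mM | run made earlier |  |
| winter | 0.20 mM | 0.22 mM | 0.18 mM | run made earlier |  |
| dusk | 0.20 mM | 0.44 mM | 0.12 mM | run made earlier |  |
| north-east | 0.20 mM | 0.220 mM (fed, over 5.0 min) | 0.120 mM | all else is in the flask from the start; the feed brings no volume worth counting | 8.0 min |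
| north-west | 0.20 mM (fed, over 5.0 min) | 0.220 mM | 0.120 mM | all else is in the flask from the start; the feed brings no volume worth counting | 8.0 min |
| north | 0.20 mM (fed, over 30 s) | 0.220 mM | 0.120 mM | all else is in the flask from the start; the feed brings no volume worth counting | 8.0 min |
| west | 0.20 mM (in portions, 5, over 5.0 min) | 0.220 mM | 0.120 mM | first portion at the start, last at 5.0 min | 8.0 min |
| south-west | 0.20 mM | 0.220 mM | 0.120 mM | everything together at the start | 8.0 min |

| summer: time / min | summer: target / % | spring: time / min | spring: target / % | winter: time / min | winter: target / % | dusk: time / min | dusk: target / % |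
|---|---|---|---|---|---|---|---|
| 1.50 | 53.9 | 0.833 | 63.2 | 0.833 | 44.8 | 2.00 | 68.7 |
| 3.00 | 53.7 | 1.33 | 63.5 | 1.33 | 44.3 | 4.00 | 67.7 |
| 5.00 | 54.4 | 2.50 | 63.2 | 2.50 | 44.7 | 6.00 | 67.4 |
| 6.00 | 54.4 | 5.00 | 62.9 | 5.00 | 44.2 | 8.00 | 67.5 |
| 8.00 | 54.0 | 10.0 | 63.2 | 10.0 | 44.5 | 10.0 | 67.6 |

(readings scatter by 0.5 percentage points)

- a reading or a percentage of target counts all its forms, free or not

- the flask with the highest amount of target, in percent of the substrate charged ("all alike" if they lie within 1.5 percentage points) (north-east / north-west / north / west / south-west / all alike)
- final target, as a percentage of the substrate charged, in north-east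
- final target, as a percentage of the substrate charged, in north-west
- final target, as a percentage of the substrate charged, in north
- final target, as a percentage of the substrate charged, in west
- final target, as a percentage of the substrate charged, in south-west

- I first solved the extreme with no clock, supposing that the substrate ends wholly captured and that the second nucleophile reacts to the end of its charge. The second nucleophile then holds 0.120 mM of the 0.20 mM substrate, and the first nucleophile takes the rest, so target is 40.0%.
- The other extreme has a clock: I let the first nucleophile work until τ, so that what enters later makes no target. In north-west, fed over 5.0 min, the charge that has entered by τ is 16.7%; this is the window share w, the part of the substrate charge in the flask by τ.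
- Multiplying w by the summer batch share, 54.0%, gave 9.00% for north-west.
- A picture of two stable nucleophiles waiting for fed substrate failed on the readings. If the substrate is used up between two stable nucleophiles, the selectivity factor, the ratio of the logarithms of what each keeps, should stay constant, but I read 0.338 in spring and 0.541 in winter.
- So I placed north-west at the clocked end, and below it if the true life is shorter than τ.
- In west the second portion comes at 1.25 min, later than τ, so w is 20.0% and target about 10.8%.
- North, fed in 30 s, has its whole charge in within τ, so the summer figure is merely its ceiling. North-east keeps first nucleophile arriving, so I expected its substrate to end captured and its second nucleophile to react to the end of its charge, and put it at 40.0%; south-west repeats summer.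
- The forecast, which differs from me on the substrate feeds, chose south-west, with 41%, 43%, 48%, 43% and 54% for north-east, north-west, north, west and south-west, holding that “High substrate therefore favours target”.
- The simulation put south-west highest, with 39.9%, 1.86%, 17.9%, 10.7% and 54.0% in the same order.

    first nucleophile + intermediate → target (k = 1.30 × 10⁵ M⁻¹ s⁻¹)
    second nucleophile + intermediate → other capture product (k = 1.30 × 10⁵ M⁻¹ s⁻¹)
    crystals ⇌ target, rate k3*(cs3 - [target]) while solid is left; crystals form when [target] > cs3 (solubility = 0.00220 mM, k = 0.550 s⁻¹)
    first nucleophile → decomposed reagent (k = 0.140 s⁻¹)
    first nucleophile + target → over-reaction product (k = 110 M⁻¹ s⁻¹)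
    substrate ⇌ intermediate (K = 0.270, k = 0.380 s⁻¹)

- North-west ended under its clocked 9.00%, and west landed beside its 10.8%. In south-west the half-life of first nucleophile by decomposition alone is 0.083 min, far shorter than the 5.0 min feed, and τ is ten times that half-life. North-west ended with 0% of its first nucleophile, 0.216 mM of decomposed reagent from the 0.220 mM charged, and 30.0% of its substrate unreacted.

The numbers in the tables are calculated on assumed constants, noise included.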